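**Retrosynthetic overview**

- The CH2 bridge between arene C7 and pyranone C3 is cut last, giving the acylphloroglucinol dihydrobenzofuran, formaldehyde and 6-ethyl-4-hydroxy-5-methylpyran-2-one.
- The strategy rests on the dihydrofuran ring: C3 is an unsubstituted benzylic CH2 on C3a, ortho to the O1-bearing C7a, and the only stereocenter, C2, is an allylic carbon bonded to O1, C3 and the 1,1-disubstituted alkene carbon.
- That ring is therefore cut at C3–C2 and O1–C2, giving an ortho-quinone methide (from a phenolic Mannich salt of bis-MOM phloroacetophenone) and an allyl sulfonium ylide that carries the whole C9 dienyl chain on a C2-symmetric chiral thiolane.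
- Ring order: the benzene ring is bought, the pyranone is closed within its own fragment, the dihydrofuran is closed in the [4+1] annulation, and the methylene bridge is made at the end.

Key step: step 11

Assumption: the (2R,5R)-thiolane is taken to deliver the (R) configuration at C2, by analogy with the ylide face that its benzyl and allyl ylides present to aldehydes; this sense must be confirmed on the first annulation product, and if it is reversed the (2S,5S)-sulfide, made in the same two steps from (2R,5R)-hexane-2,5-diol, is used instead.

**Route**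

Step 1
Reactants: 1 2,4,6-trihydroxyacetophenone
Product: 2 1-[4-(benzyloxy)-2,6-dihydroxyphenyl]ethan-1-one
Conditions: BnBr (1.0 equiv), K2CO3 (1.1 equiv), DMF, 0 °C to rt
Reagents that add atoms: benzyl bromide, BrCc1ccccc1
Why: Williamson ether synthesis in which the 4-OH, para to the acetyl and not hydrogen-bonded to it, is the most acidic and most accessible hydroxyl, so one equivalent of base and halide should favour the 4-O-benzyl ether, with over-alkylated material removed by chromatography.

Step 2
Reactants: 2 1-[4-(benzyloxy)-2,6-dihydroxyphenyl]ethan-1-one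
Product: 3 1-[4-(benzyloxy)-2,6-bis(methoxymethoxy)phenyl]ethan-1-one
Conditions: NaH (2.5 equiv), MOMCl (2.5 equiv), DMF, 0 °C to rt
Reagents that add atoms: chloromethyl methyl ether, COCCl
Why: O-alkylation of the bis-sodium phenoxide (MOM protection), full deprotonation with NaH being needed because both hydroxyls are hydrogen-bonded to the acetyl group and react poorly under amine-base conditions.

Step 3
Reactants: 3 1-[4-(benzyloxy)-2,6-bis(methoxymethoxy)phenyl]ethan-1-one
Product: 4 1-[4-hydroxy-2,6-bis(methoxymethoxy)phenyl]ethan-1-one
Conditions: H2 (1 atm), Pd/C (10%), EtOAc, rt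
Reagents that add atoms: none
Why: catalytic hydrogenolysis of the aryl benzyl ether, which should leave the MOM acetals and the hindered, doubly ortho-substituted aryl ketone untouched.

Step 4
Reactants: 4 1-[4-hydroxy-2,6-bis(methoxymethoxy)phenyl]ethan-1-one; 5 formaldehyde (as paraformaldehyde)
Product: 7 1-{3-[(dimethylamino)methyl]-4-hydroxy-2,6-bis(methoxymethoxy)phenyl}ethan-1-one, via (dimethylamino)methanol 6 (not isolated)
Conditions: (CH2O)n (1.05 equiv), Me2NH (40% in water, 1.1 equiv), EtOH, rt to 50 °C
Reagents that add atoms: dimethylamine, CNC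
Why: phenolic Mannich reaction at one of the two equivalent positions ortho to the free hydroxyl of an electron-rich phloroglucinol ring, run under neutral amine conditions so that the acetyl methyl is not aminomethylated and with one equivalent of reagent to limit double substitution.

Step 5
Reactants: 7 1-{3-[(dimethylamino)methyl]-4-hydroxy-2,6-bis(methoxymethoxy)phenyl}ethan-1-one
Product: 8 1-[3-acetyl-6-hydroxy-2,4-bis(methoxymethoxy)phenyl]-N,N,N-trimethylmethanaminium iodide
Conditions: MeI (3 equiv), acetone, rt, dark
Reagents that add atoms: iodomethane, CI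
Why: Menshutkin quaternisation, the tertiary amine being far more nucleophilic than the neutral phenol in the absence of base, and the salt should precipitate from acetone.

Step 6
Reactants: 9 2-methylprop-2-en-1-ol; 10 1-bromo-3-methylbut-2-ene (prenyl bromide)
Product: 12 6-methyl-2-methylidenehept-5-en-1-ol, via dilithiated 2-methylprop-2-en-1-ol 11 (not isolated)
Conditions: n-BuLi (2.1 equiv), TMEDA (2.1 equiv), Et2O, 0 °C to rt; then 10, THF, −78 °C to rt; H2O
Reagents that add atoms: none
Why: alkoxide-directed allylic lithiation of the methyl group gives an O,C-dianion whose carbon end is the more nucleophilic site, and its SN2 alkylation by the primary allylic bromide extends the chain by the prenyl unit.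

Step 7
Reactants: 12 6-methyl-2-methylidenehept-5-en-1-ol
Product: 13 2-(bromomethyl)-6-methylhepta-1,5-diene
Conditions: PBr3 (0.4 equiv), pyridine (catalytic), Et2O, −10 to 0 °C
Reagents that add atoms: phosphorus tribromide, BrP(Br)Br
Why: conversion of a primary allylic alcohol to the bromide with PBr3 as used for geranyl-type alcohols, in which allylic transposition is degenerate for this 2-substituted allyl unit and the low temperature with pyridine buffer should protect the trisubstituted alkene from HBr.

Step 8
Reactants: 14 (2S,5S)-hexane-2,5-diol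
Product: 15 (2S,5S)-hexane-2,5-diyl dimethanesulfonate
Conditions: MsCl (2.4 equiv), Et3N (3 equiv), CH2Cl2, −20 to 0 °C
Reagents that add atoms: methanesulfonyl chloride, CS(=O)(=O)Cl
Why: O-sulfonylation (mesylation) that breaks no C–O bond, so both stereocenters are retained.

Step 9
Reactants: 15 (2S,5S)-hexane-2,5-diyl dimethanesulfonate
Product: 16 (2R,5R)-2,5-dimethylthiolane
Conditions: Na2S·9H2O (1.2 equiv), DMSO, rt; pentane extraction, careful distillation
Reagents that add atoms: sodium sulfide, [Na+].[Na+].[S-2]
Why: double SN2 thioetherification, intermolecular and then 5-exo-tet, each displacement inverting its carbon so that the (2S,5S)-dimesylate should give the trans (2R,5R)-thiolane.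

Step 10
Reactants: 13 2-(bromomethyl)-6-methylhepta-1,5-diene; 16 (2R,5R)-2,5-dimethylthiolane
Product: 17 (2R,5R)-2,5-dimethyl-1-(6-methyl-2-methylidenehept-5-en-1-yl)thiolan-1-ium tetrafluoroborate
Conditions: 16 (1.2 equiv), NaBF4 (3 equiv), acetone, rt, 48 h
Reagents that add atoms: sodium tetrafluoroborate, [Na+].F[B-](F)(F)F
Why: S-alkylation of the sulfide by the reactive allylic bromide with anion metathesis, the precipitation of NaBr driving the reversible alkylation and exchanging bromide for non-nucleophilic tetrafluoroborate, while the C2 symmetry of the thiolane means no sulfur stereocenter is formed.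

Step 11
Reactants: 8 1-[3-acetyl-6-hydroxy-2,4-bis(methoxymethoxy)phenyl]-N,N,N-trimethylmethanaminium iodide; 17 (2R,5R)-2,5-dimethyl-1-(6-methyl-2-methylidenehept-5-en-1-yl)thiolan-1-ium tetrafluoroborate
Product: 21 1-[(2R)-4,6-bis(methoxymethoxy)-2-(6-methylhepta-1,5-dien-2-yl)-2,3-dihydro-1-benzofuran-5-yl]ethan-1-one, via allyl sulfonium ylide 18 (not isolated), via ortho-quinone methide 19 (not isolated), via phenoxide sulfonium betaine 20 (not isolated)
Conditions: 17 (1.5 equiv), Cs2CO3 (3.5 equiv), MeCN/CH2Cl2 (1:1), −20 °C to rt
Reagents that add atoms: none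
Why: Proposed new method: carbonate deprotonates the phenol of 8, whose ammonium phenoxide loses trimethylamine by 1,4-elimination to the ortho-quinone methide 19, and it reversibly deprotonates the S–CH2 of 17 to the allyl ylide 18, whose α-carbon adds to the exocyclic CH2 of 19 in a rearomatising conjugate addition to give betaine 20, in which the phenoxide then displaces the sulfide. The closest known reaction types are the [4+1] annulation of in situ ortho-quinone methides with stabilised sulfonium or ammonium ylides to 2-substituted 2,3-dihydrobenzofurans and the aldehyde epoxidation with allyl and methallyl ylides of this thiolane, and what is new is the use of a semistabilised chiral allyl ylide on a quinone methide. The dihydrofuran ring is closed at the O1–C2 bond by a 5-exo-tet SN2 displacement at the allylic sulfonium carbon, the C3–C2 bond having been made just before in the intermolecular addition. C2 is set in that C–C bond formation by the C2-symmetric (2R,5R)-thiolane, which leaves sulfur non-stereogenic and shields one face of the ylide carbon, and the closure inverts this carbon cleanly, so that the (S)-configured sulfonium carbon of 20 becomes (R)-C2. The step needs enantiofacial selectivity at the ylide carbon, α- rather than γ-attack of the allyl ylide, closure faster than re-deprotonation of 20, and ring formation through the oxygen para to the acetyl; these are served by the irreversible, aromatisation-driven addition to an unhindered CH2 terminus, by the fast intramolecular closure, by the two MOM ethers that leave a single phenoxide and screen the acetyl carbonyl from the ylide, and by the tertiary ring α-carbons of the thiolanium, which disfavour ring ylides and their [2,3] shift.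

Step 12
Reactants: 21 1-[(2R)-4,6-bis(methoxymethoxy)-2-(6-methylhepta-1,5-dien-2-yl)-2,3-dihydro-1-benzofuran-5-yl]ethan-1-one
Product: 22 1-[(2R)-4,6-dihydroxy-2-(6-methylhepta-1,5-dien-2-yl)-2,3-dihydro-1-benzofuran-5-yl]ethan-1-one
Conditions: 3 M HCl (aqueous)/MeOH (1:10), rt
Reagents that add atoms: none
Why: acid-catalysed acetal exchange (MOM deprotection), which is fast for MOM ethers ortho to an aryl ketone, so dilute acid at room temperature should spare the trisubstituted alkene and the allylic aryl ether and leave C2 untouched.

Step 13
Reactants: 23 methyl 3-oxopentanoate; 24 methyl propanoate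
Product: 26 methyl 4-methyl-3,5-dioxoheptanoate, via keto ester dianion 25 (not isolated)
Conditions: NaH (1.1 equiv), THF, 0 °C; n-BuLi (1.05 equiv), 0 °C; 24 (0.5 equiv), 0 °C to rt; aqueous HCl
Reagents that add atoms: none
Why: Claisen acylation of the Huckin–Weiler dianion at its more nucleophilic γ-carbon (C4), with two equivalents of dianion per ester because the diketo ester formed is more acidic and quenches one of them.

Step 14
Reactants: 26 methyl 4-methyl-3,5-dioxoheptanoate
Product: 27 6-ethyl-4-hydroxy-5-methyl-2H-pyran-2-one
Conditions: DBU (1.2 equiv), toluene, reflux; aqueous HCl wash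
Reagents that add atoms: none
Why: base-mediated lactonisation in which the enol oxygen of the C5 ketone attacks the methyl ester in a six-membered closure, driven by loss of methanol and formation of the conjugated 4-hydroxypyranone.

Step 15
Reactants: 22 1-[(2R)-4,6-dihydroxy-2-(6-methylhepta-1,5-dien-2-yl)-2,3-dihydro-1-benzofuran-5-yl]ethan-1-one; 27 6-ethyl-4-hydroxy-5-methyl-2H-pyran-2-one; 5 formaldehyde (as paraformaldehyde)
Product: 29 3-{[(2R)-5-acetyl-4,6-dihydroxy-2-(6-methylhepta-1,5-dien-2-yl)-2,3-dihydro-1-benzofuran-7-yl]methyl}-6-ethyl-4-hydroxy-5-methyl-2H-pyran-2-one, via 6-ethyl-5-methyl-3-methylidenepyran-2,4-dione 28 (not isolated)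
Conditions: 27 (2.5 equiv), (CH2O)n (1.5 equiv), ethylenediammonium diacetate (10 mol%), MeCN, rt to 40 °C
Reagents that add atoms: none
Why: three-component Knoevenagel condensation and Michael-type arene addition (carba-Betti reaction), in which the pyranone C3 and formaldehyde give the 3-methylidene dione 28 that is trapped by C7, the only free and doubly oxygen-activated arene carbon of 22, with excess pyranone used to suppress arene homodimer and no effect on C2.

**Compound list**

1 | 2,4,6-trihydroxyacetophenone | CC(=O)c1c(O)cc(O)cc1O | starting material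
2 | 1-[4-(benzyloxy)-2,6-dihydroxyphenyl]ethan-1-one | CC(=O)c1c(O)cc(OCc2ccccc2)cc1O | intermediate
3 | 1-[4-(benzyloxy)-2,6-bis(methoxymethoxy)phenyl]ethan-1-one | CC(=O)c1c(OCOC)cc(OCc2ccccc2)cc1OCOC | intermediate
4 | 1-[4-hydroxy-2,6-bis(methoxymethoxy)phenyl]ethan-1-one | CC(=O)c1c(OCOC)cc(O)cc1OCOC | intermediate
5 | formaldehyde (used as paraformaldehyde) | C=O | starting material
6 | (dimethylamino)methanol | CN(C)CO | intermediate
7 | 1-{3-[(dimethylamino)methyl]-4-hydroxy-2,6-bis(methoxymethoxy)phenyl}ethan-1-one | CC(=O)c1c(OCOC)cc(O)c(CN(C)C)c1OCOC | intermediate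
8 | 1-[3-acetyl-6-hydroxy-2,4-bis(methoxymethoxy)phenyl]-N,N,N-trimethylmethanaminium iodide | CC(=O)c1c(OCOC)cc(O)c(C[N+](C)(C)C)c1OCOC.[I-] | intermediate
9 | 2-methylprop-2-en-1-ol | C=C(C)CO | starting material
10 | 1-bromo-3-methylbut-2-ene (prenyl bromide) | CC(C)=CCBr | starting material
11 | dilithiated 2-methylprop-2-en-1-ol | [Li]CC(=C)CO[Li] | intermediate
12 | 6-methyl-2-methylidenehept-5-en-1-ol | C=C(CO)CCC=C(C)C | intermediate
13 | 2-(bromomethyl)-6-methylhepta-1,5-diene | C=C(CBr)CCC=C(C)C | intermediate
14 | (2S,5S)-hexane-2,5-diol | C[C@H](O)CC[C@H](C)O | starting material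
15 | (2S,5S)-hexane-2,5-diyl dimethanesulfonate | C[C@H](OS(C)(=O)=O)CC[C@H](C)OS(C)(=O)=O | intermediate
16 | (2R,5R)-2,5-dimethylthiolane | C[C@@H]1CC[C@@H](C)S1 | intermediate
17 | (2R,5R)-2,5-dimethyl-1-(6-methyl-2-methylidenehept-5-en-1-yl)thiolan-1-ium tetrafluoroborate | C[C@@H]1CC[C@@H](C)[S+]1CC(=C)CCC=C(C)C.F[B-](F)(F)F | intermediate
18 | (2R,5R)-2,5-dimethylthiolan-1-ium-1-yl 6-methyl-2-methylidenehept-5-en-1-ylide | C[C@@H]1CC[C@@H](C)[S+]1[CH-]C(=C)CCC=C(C)C | intermediate
19 | 4-acetyl-3,5-bis(methoxymethoxy)-6-methylidenecyclohexa-2,4-dien-1-one | CC(=O)C1=C(OCOC)C(=C)C(=O)C=C1OCOC | intermediate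
20 | 4-acetyl-2-{(2S)-2-[(2R,5R)-2,5-dimethylthiolan-1-ium-1-yl]-7-methyl-3-methylideneoct-6-en-1-yl}-3,5-bis(methoxymethoxy)phenolate | C=C(CCC=C(C)C)[C@H](Cc1c([O-])cc(OCOC)c(C(C)=O)c1OCOC)[S+]1[C@H](C)CC[C@H]1C | intermediate
21 | 1-[(2R)-4,6-bis(methoxymethoxy)-2-(6-methylhepta-1,5-dien-2-yl)-2,3-dihydro-1-benzofuran-5-yl]ethan-1-one | C=C(CCC=C(C)C)[C@H]1Cc2c(OCOC)c(C(C)=O)c(OCOC)cc2O1 | intermediate
22 | 1-[(2R)-4,6-dihydroxy-2-(6-methylhepta-1,5-dien-2-yl)-2,3-dihydro-1-benzofuran-5-yl]ethan-1-one | C=C(CCC=C(C)C)[C@H]1Cc2c(O)c(C(C)=O)c(O)cc2O1 | intermediate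
23 | methyl 3-oxopentanoate | CCC(=O)CC(=O)OC | starting material
24 | methyl propanoate | CCC(=O)OC | starting material
25 | sodium lithium dianion of methyl 3-oxopentanoate | CC=C([O-])C=C([O-])OC.[Na+].[Li+] | intermediate
26 | methyl 4-methyl-3,5-dioxoheptanoate | CCC(=O)C(C)C(=O)CC(=O)OC | intermediate
27 | 6-ethyl-4-hydroxy-5-methyl-2H-pyran-2-one | CCc1oc(=O)cc(O)c1C | intermediate
28 | 6-ethyl-5-methyl-3-methylidene-2H-pyran-2,4(3H)-dione | CCC1=C(C)C(=O)C(=C)C(=O)O1 | intermediate
29 | 3-{[(2R)-5-acetyl-4,6-dihydroxy-2-(6-methylhepta-1,5-dien-2-yl)-2,3-dihydro-1-benzofuran-7-yl]methyl}-6-ethyl-4-hydroxy-5-methyl-2H-pyran-2-one (CNP0294086.1) | C=C(CCC=C(C)C)[C@H]1Cc2c(O)c(C(C)=O)c(O)c(Cc3c(O)c(C)c(CC)oc3=O)c2O1 | target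

**Step count**

Total step count: 15. Longest linear sequence: 8 steps (steps 1, 2, 3, 4, 5, 11, 12, 15).

**Steps most likely to fail**

1. Step 11 (proposed new method). Facial discrimination at the ylide carbon may be insufficient, the configuration may erode through re-deprotonation of the betaine before ring closure, and the quinone methide may oligomerise while the ylide concentration is low.
Fallback with known chemistry, setting out from 4 and returning at 21: ortho-iodination of phenol 4 (N-iodosuccinimide, MeCN, 0 °C) should give 1-[4-hydroxy-3-iodo-2,6-bis(methoxymethoxy)phenyl]ethan-1-one F1. A Larock-type heteroannulation of F1 with bought myrcene (7-methyl-3-methylideneocta-1,6-diene, C=CC(=C)CCC=C(C)C), run with Pd2(dba)3, a chiral sulfinamide-phosphine ligand and K2CO3 in toluene with warming, should then give 21 directly. The aryl group adds to the terminal CH2 of the vinyl group and the phenoxide closes on the internal end of the resulting π-allyl palladium, which builds the same C3–C2 and O1–C2 bonds. The asymmetric form of this diene annulation is known for 2-substituted butadienes, and the ligand enantiomer would be chosen for (R)-C2, with enrichment by preparative chiral chromatography if needed.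

2. Step 15. Homo-coupling of either partner through formaldehyde may compete with the cross-coupling, and the methylidene dione may be consumed by other pathways before the arene traps it.
Fallback, setting out from 27 and returning at 29: the pyranone 27 is aminomethylated at C3 with N,N-dimethylmethyleneiminium iodide in CH2Cl2 to give the isolated Mannich base 3-[(dimethylamino)methyl]-6-ethyl-4-hydroxy-5-methyl-2H-pyran-2-one F2. F2 is then heated with 22 in dioxane at 80 to 100 °C, so that the methylidene dione is released slowly by loss of dimethylamine only in the presence of the arene and no free formaldehyde meets 22.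

3. Step 4. Aminomethylation may run on to both positions ortho to the phenol, or be sluggish at a position crowded by the hydroxyl and a MOM ether.
Fallback, setting out from 4 and returning at 7: magnesium-mediated ortho-formylation of 4 (MgCl2, Et3N, (CH2O)n, MeCN, reflux), which is self-limiting because the formyl group deactivates the ring, should give 5-acetyl-2-hydroxy-4,6-bis(methoxymethoxy)benzaldehyde F3. Reductive amination of F3 with dimethylamine and NaBH(OAc)3 in 1,2-dichloroethane, which should not touch the hindered aryl ketone, then gives 7.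

**Further compounds**

F1 | step 11 | 1-[4-hydroxy-3-iodo-2,6-bis(methoxymethoxy)phenyl]ethan-1-one | CC(=O)c1c(OCOC)cc(O)c(I)c1OCOC
F2 | step 15 | 3-[(dimethylamino)methyl]-6-ethyl-4-hydroxy-5-methyl-2H-pyran-2-one | CCc1oc(=O)c(CN(C)C)c(O)c1C
F3 | step 4 | 5-acetyl-2-hydroxy-4,6-bis(methoxymethoxy)benzaldehyde | CC(=O)c1c(OCOC)cc(O)c(C=O)c1OCOC
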